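The target is cut between the ketone carbonyl carbon on C6 of the 2H-chromene and the benzylic CH2. Both carbons are electrophilic by nature: one is an aldehyde carbon, the other the exocyclic carbon of the p-quinone methide that the para-hydroxyl of the benzyl ring opens. A carbene catalyst reverses the polarity of the formyl group of the fully substituted, unprotected 5-hydroxy-7-methoxy-8-prenylchromene-6-carbaldehyde, and its Breslow intermediate adds 1,6 to the transient quinone methide, so ketone and free phenol appear in one protecting-group-free last operation. The aldehyde arises in three steps from 2,4-dihydroxy-6-methoxybenzaldehyde by chromene annulation with prenal and an O-prenylation/para-Claisen–Cope relay to C8.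

Key step: step 4

Assumption: compounds 1, 2, 5 and 10 are taken as catalogue compounds; the target has no stereocentre, so no step needs stereocontrol.

Step 1
Reactants: 1 2,4-dihydroxy-6-methoxybenzaldehyde; 2 3-methylbut-2-enal (prenal)
Product: 4 5-hydroxy-7-methoxy-2,2-dimethyl-2H-chromene-6-carbaldehyde, via o-quinone methide dienone 3 (not isolated)
Conditions: 2 (2 equiv), pyridine, 120 °C, sealed tube
Reagents that add atoms: none
Why: Base-mediated condensation of the enal at C3 of the resorcinol and loss of water give the o-quinone methide 3, which closes by oxa-6π electrocyclisation (formal [3+3] chromene annulation); the formyl-chelated 2-OH stays out so that the free 4-OH becomes the ring oxygen, and chelate-induced bond fixation should direct the new C–C bond to C3 and not to C5.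

Step 2
Reactants: 4 5-hydroxy-7-methoxy-2,2-dimethyl-2H-chromene-6-carbaldehyde; 5 1-bromo-3-methylbut-2-ene (prenyl bromide)
Product: 6 7-methoxy-2,2-dimethyl-5-[(3-methylbut-2-en-1-yl)oxy]-2H-chromene-6-carbaldehyde
Conditions: K2CO3, DMF, 50 °C
Reagents that add atoms: none
Why: Williamson etherification: the only phenol of 4, although hydrogen-bonded to the formyl group, is deprotonated by carbonate in DMF and alkylated on oxygen by the primary allylic bromide (SN2).

Step 3
Reactants: 6 7-methoxy-2,2-dimethyl-5-[(3-methylbut-2-en-1-yl)oxy]-2H-chromene-6-carbaldehyde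
Product: 9 5-hydroxy-7-methoxy-2,2-dimethyl-8-(3-methylbut-2-en-1-yl)-2H-chromene-6-carbaldehyde, via ortho-dienone 7 (not isolated), via para-dienone 8 (not isolated)
Conditions: PhNEt2, 190 °C, sealed tube, Ar
Reagents that add atoms: none
Why: Para-Claisen rearrangement (aromatic Claisen then Cope): both ortho positions of the aryl prenyl ether are substituted, so dienone 7 cannot enolise and passes its 1,1-dimethylallyl group by a second [3,3] shift to C8, the only ring carbon bearing hydrogen, where enolisation of 8 restores the phenol and the double allylic inversion returns the linear prenyl group.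

Step 4
Reactants: 9 5-hydroxy-7-methoxy-2,2-dimethyl-8-(3-methylbut-2-en-1-yl)-2H-chromene-6-carbaldehyde; 10 tert-butyl[4-(bromomethyl)phenoxy]dimethylsilane
Product: 12 1-[5-hydroxy-7-methoxy-2,2-dimethyl-8-(3-methylbut-2-en-1-yl)-2H-chromen-6-yl]-2-(4-hydroxyphenyl)ethan-1-one (target), via p-quinone methide 11 (not isolated)
Conditions: 2-(pentafluorophenyl)-6,7-dihydro-5H-pyrrolo[2,1-c][1,2,4]triazolium BF4 (20 mol%), CsF (4 equiv), 18-crown-6, THF, 25–40 °C, 10 (1.5 equiv) added by syringe pump; then aq. NH4Cl
Reagents that add atoms: none
Why: Proposed new method: fluoride removes the silyl group of 10 and the phenoxide expels bromide, feeding the parent p-quinone methide 11 into the flask at low concentration, while the triazolylidene adds to the formyl group of 9 and proton transfer gives the Breslow intermediate, an acyl anion equivalent. Its carbinol carbon should add to the exocyclic CH2 of 11 in a 1,6-sense, driven by re-aromatisation to the phenoxide, and collapse of the adduct releases the carbene and the aryl ketone, so that the C(=O)–CH2 bond is made from two carbons that are both electrophilic by nature. The closest known reaction types are the carbene-catalysed 1,6-hydroacylation of isolable δ-aryl-2,6-di-tert-butyl p-quinone methides with aromatic aldehydes and the carbene-catalysed acylation of fluoride-generated o-quinone methides; new here are the unsubstituted, transient p-quinone methide and the 2,6-disubstituted salicylaldehyde as donor. No ring is closed and no stereocentre is formed. The step needs C- over O-benzylation and a carbene that survives the bromide: O-adducts of 11 with the phenoxides of 9 or 12, and its adduct with the carbene, are 4-hydroxybenzyl derivatives expected to re-ionise to 11 under the basic conditions, whereas C-acylation is irreversible and drains these equilibria, and slow addition keeps 10 and 11 scarce. The small, planar, electron-poor C6F5-triazolylidene is chosen because the formyl group is flanked by 5-OH and 7-OMe, and the isolated prenyl and chromene double bonds are no acceptors for the acyl anion equivalent.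

Compound list
1 | 2,4-dihydroxy-6-methoxybenzaldehyde | COc1cc(O)cc(O)c1C=O | starting material
2 | 3-methylbut-2-enal (prenal) | CC(C)=CC=O | starting material
3 | 2-hydroxy-6-methoxy-3-(3-methylbut-2-en-1-ylidene)-4-oxocyclohexa-1,5-diene-1-carbaldehyde (o-quinone methide) | COC1=CC(=O)C(=CC=C(C)C)C(O)=C1C=O | intermediate
4 | 5-hydroxy-7-methoxy-2,2-dimethyl-2H-chromene-6-carbaldehyde | COc1cc2OC(C)(C)C=Cc2c(O)c1C=O | intermediate
5 | 1-bromo-3-methylbut-2-ene (prenyl bromide) | CC(C)=CCBr | starting material
6 | 7-methoxy-2,2-dimethyl-5-[(3-methylbut-2-en-1-yl)oxy]-2H-chromene-6-carbaldehyde | COc1cc2OC(C)(C)C=Cc2c(OCC=C(C)C)c1C=O | intermediate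
7 | 7-methoxy-2,2-dimethyl-6-(2-methylbut-3-en-2-yl)-5-oxo-5,6-dihydro-2H-chromene-6-carbaldehyde (ortho-dienone, racemic) | COC1=CC2=C(C=CC(C)(C)O2)C(=O)C1(C=O)C(C)(C)C=C | intermediate
8 | 7-methoxy-2,2-dimethyl-8-(3-methylbut-2-en-1-yl)-5-oxo-5,8-dihydro-2H-chromene-6-carbaldehyde (para-dienone, racemic) | COC1=C(C=O)C(=O)C2=C(OC(C)(C)C=C2)C1CC=C(C)C | intermediate
9 | 5-hydroxy-7-methoxy-2,2-dimethyl-8-(3-methylbut-2-en-1-yl)-2H-chromene-6-carbaldehyde | COc1c(CC=C(C)C)c2OC(C)(C)C=Cc2c(O)c1C=O | intermediate
10 | tert-butyl[4-(bromomethyl)phenoxy]dimethylsilane | CC(C)(C)[Si](C)(C)Oc1ccc(CBr)cc1 | starting material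
11 | 4-methylidenecyclohexa-2,5-dien-1-one (p-quinone methide) | C=C1C=CC(=O)C=C1 | intermediate
12 | 1-[5-hydroxy-7-methoxy-2,2-dimethyl-8-(3-methylbut-2-en-1-yl)-2H-chromen-6-yl]-2-(4-hydroxyphenyl)ethan-1-one | COc1c(CC=C(C)C)c2c(c(O)c1C(=O)Cc1ccc(O)cc1)C=CC(C)(C)O2 | target

Total step count: 4
Longest linear sequence: 4 steps (1 → 4 → 6 → 9 → 12)

Steps most likely to fail

Step 4 (proposed new method). The Breslow intermediate may form too slowly at a formyl group that is substituted on both sides and deactivated as its phenoxide, so that the quinone methide oligomerises, or the carbene may be captured irreversibly by the bromide or the quinone methide. The fallback uses known chemistry, sets out from 9 and returns at 12. The phenol of 9 is protected with NaH and chloromethyl methyl ether in DMF at 0 °C to give 7-methoxy-5-(methoxymethoxy)-2,2-dimethyl-8-(3-methylbut-2-en-1-yl)-2H-chromene-6-carbaldehyde F1. Bromide 10 is converted with magnesium in ether at high dilution into {4-[(tert-butyldimethylsilyl)oxy]benzyl}magnesium bromide F2, which is added to F1 at −78 to 0 °C and quenched with aqueous NH4Cl to give the racemic carbinol 2-{4-[(tert-butyldimethylsilyl)oxy]phenyl}-1-[7-methoxy-5-(methoxymethoxy)-2,2-dimethyl-8-(3-methylbut-2-en-1-yl)-2H-chromen-6-yl]ethan-1-ol F3. Dess–Martin oxidation in buffered CH2Cl2 should give the protected ketone 2-{4-[(tert-butyldimethylsilyl)oxy]phenyl}-1-[7-methoxy-5-(methoxymethoxy)-2,2-dimethyl-8-(3-methylbut-2-en-1-yl)-2H-chromen-6-yl]ethan-1-one F4. TBAF in THF followed by dilute HCl in methanol at 40 °C removes the silyl and methoxymethyl groups and should give 12.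

Step 3. Dienone 7 may fragment with loss of the C5 unit back to phenol 4, or the material may decompose at the temperature the double sigmatropic shift needs. The fallback sets out from 4, bypasses 6 and returns at 9. Iodination of 4 with N-iodosuccinimide in MeCN at 0 °C, directed para to the free phenol to the only unsubstituted ring carbon, should give 5-hydroxy-8-iodo-7-methoxy-2,2-dimethyl-2H-chromene-6-carbaldehyde F5. Stille coupling of F5 with tributyl(3-methylbut-2-en-1-yl)stannane and Pd(PPh3)4 in DMF at 90 °C should deliver the linear prenyl group and give 9.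

Step 1. The enal may condense at C5 instead of C3, or the ring may close through the chelated 2-OH, so that isomeric chromenes form. The fallback sets out from 1 and returns at 4. The more acidic, unchelated 4-OH is alkylated with 3-chloro-3-methylbut-1-yne (K2CO3, KI and CuI as catalysts, acetone, reflux) to give 2-hydroxy-6-methoxy-4-[(2-methylbut-3-yn-2-yl)oxy]benzaldehyde F6, which fixes the ring oxygen. Heating F6 in N,N-diethylaniline at 190 °C should give 4 by propargyl Claisen rearrangement, 1,5-hydrogen shift and oxa-6π closure; the direction towards C3 is the one known for formyl- and acyl-chelated resorcinol ethers.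

Further compounds
F1 | step 4 | 7-methoxy-5-(methoxymethoxy)-2,2-dimethyl-8-(3-methylbut-2-en-1-yl)-2H-chromene-6-carbaldehyde | COc1c(CC=C(C)C)c2OC(C)(C)C=Cc2c(OCOC)c1C=O
F2 | step 4 | {4-[(tert-butyldimethylsilyl)oxy]benzyl}magnesium bromide | CC(C)(C)[Si](C)(C)Oc1ccc(C[Mg]Br)cc1
F3 | step 4 | 2-{4-[(tert-butyldimethylsilyl)oxy]phenyl}-1-[7-methoxy-5-(methoxymethoxy)-2,2-dimethyl-8-(3-methylbut-2-en-1-yl)-2H-chromen-6-yl]ethan-1-ol (racemic) | COc1c(CC=C(C)C)c2OC(C)(C)C=Cc2c(OCOC)c1C(O)Cc1ccc(O[Si](C)(C)C(C)(C)C)cc1
F4 | step 4 | 2-{4-[(tert-butyldimethylsilyl)oxy]phenyl}-1-[7-methoxy-5-(methoxymethoxy)-2,2-dimethyl-8-(3-methylbut-2-en-1-yl)-2H-chromen-6-yl]ethan-1-one | COc1c(CC=C(C)C)c2OC(C)(C)C=Cc2c(OCOC)c1C(=O)Cc1ccc(O[Si](C)(C)C(C)(C)C)cc1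
F5 | step 3 | 5-hydroxy-8-iodo-7-methoxy-2,2-dimethyl-2H-chromene-6-carbaldehyde | COc1c(I)c2OC(C)(C)C=Cc2c(O)c1C=O
F6 | step 1 | 2-hydroxy-6-methoxy-4-[(2-methylbut-3-yn-2-yl)oxy]benzaldehyde | COc1cc(OC(C)(C)C#C)cc(O)c1C=O
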